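## Retrosynthetic overview

1. Atom numbers: ring A = C1–C5 and C10, ring B = C5–C10, C11 = OCH2 on C9, C12 = exocyclic CH2 on C8. Endgame: the C11–O aryl ether by Mitsunobu reaction with umbelliferone, C8=C12 by Wittig methylenation of a C6=C7–C8=O enone, the axial C3–OH by bulky-hydride reduction of the 3-ketone.
2. Key disconnection: ring A is opened at C1–C10 and C2–C3. Both bonds form in one iron-hydride radical–polar crossover annulation of the ring-B aldehyde 9 with acrolein (C1–C2); the formyl group that acrolein leaves on C2 is then removed by oxidation and decarboxylation.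
3. Enabling feature: in ring A the carbinol carbon C3 is flanked by the gem-dimethyl quaternary C4, so a C3 aldehyde cannot enolise, and its γ-carbon (C3–C4–C5–C10) is the methyl-bearing quaternary C10. Reading the C10 methyl as a former exocyclic CH2 makes ring A the product of a γ,δ-unsaturated neopentyl aldehyde and a two-carbon acceptor.
4. Ring B (all-cis C5/C8/C9, C10=CH2, C6=C7, C11) comes from one endo Diels–Alder reaction of siloxydiene 4 with ethyl buta-2,3-dienoate; the cis C5/C9 pair later steers the C10 stereocentre.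
5. Order of ring formation: ring B (step 3), then ring A (step 6); the coumarin bicycle is bought and attached last (step 14).

Key step: step 6

Remarks on the chemistry: C2 and C3 of 13, 14 and 15 (and of F4) are expected as epimer mixtures and are left open in the SMILES, because both centres are erased in steps 7 and 8 and C3 is reset in step 9. Compounds 1 and 5 are taken as catalogue chemicals. TBS = tert-butyldimethylsilyl, TBDPS = tert-butyldiphenylsilyl.

## Route

Step 1
Reactants: 1 2,2-dimethylpent-4-enenitrile; 2 (E)-but-2-enal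
Product: 3 (4E)-2,2-dimethyl-6-oxohex-4-enenitrile
Conditions: 2 (5 equiv), second-generation Grubbs catalyst RuCl2(=CHPh)(H2IMes)(PCy3) (3 mol%), CH2Cl2, 40 °C
Reagents that add atoms: none
Why: Olefin cross-metathesis of a terminal alkene with an enal is a reliable route to (E)-enals, and the nitrile on the remote quaternary carbon should not interfere.

Step 2
Reactants: 3 (4E)-2,2-dimethyl-6-oxohex-4-enenitrile
Product: 4 (3E,5E)-6-(TBS-oxy)-2,2-dimethylhexa-3,5-dienenitrile
Conditions: TBSOTf, Et3N, CH2Cl2, 0 °C to rt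
Reagents that add atoms: tert-butyldimethylsilyl trifluoromethanesulfonate, CC(C)(C)[Si](C)(C)OS(=O)(=O)C(F)(F)F
Why: O-Silylation of the enal with γ-deprotonation (silyl dienol ether formation) should give mainly the (E,E)-1-siloxydiene, the only isomer able to reach the s-cis conformation needed next; the nitrile carbon has no α-hydrogen.

Step 3
Reactants: 4 (3E,5E)-6-(TBS-oxy)-2,2-dimethylhexa-3,5-dienenitrile; 5 ethyl buta-2,3-dienoate
Product: 6 ethyl (1S,2R,5S)-2-(TBS-oxy)-5-(2-cyanopropan-2-yl)-6-methylidenecyclohex-3-ene-1-carboxylate (all-cis)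
Conditions: (R)-diphenylprolinol-derived B-(o-tolyl)oxazaborolidine·HNTf2 (20 mol%), CH2Cl2, −78 to −40 °C
Reagents that add atoms: none
Why: Proposed new method: a catalytic enantioselective Diels–Alder reaction of an allenic ester with an acyclic 1-siloxydiene, in which the cationic boron Lewis acid binds the ester carbonyl, activates only the conjugated C=C of the allene and shields one of its faces; the oxygen-bearing diene terminus C8 bonds to the ester-bearing C9 and the alkyl-bearing terminus C5 to the sp carbon C10 (ortho regiochemistry), and the endo transition state places OTBS, ester and the C5 side chain all cis, which sets C5 and C9 (and the temporary C8) in one step; the closest known reaction types are the oxazaborolidinium-catalysed Diels–Alder reaction of acrylates with siloxydienes and the auxiliary-controlled Lewis-acid Diels–Alder reaction of allenic esters; the catalyst antipode is chosen to give the (1S,2R,5S) series.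

Step 4
Reactants: 6 ethyl (1S,2R,5S)-2-(TBS-oxy)-5-(2-cyanopropan-2-yl)-6-methylidenecyclohex-3-ene-1-carboxylate
Product: 8 2-[(1S,4R,5R)-4-(TBS-oxy)-5-(hydroxymethyl)-6-methylidenecyclohex-2-en-1-yl]-2-methylpropanal, via aldimine 7 (not isolated)
Conditions: i-Bu2AlH (4.5 equiv), CH2Cl2, −78 to 0 °C; aq. potassium sodium tartrate, then aq. citric acid, rt
Reagents that add atoms: water, O
Why: i-Bu2AlH should reduce the ester to the primary alcohol while the hindered tertiary nitrile stops at the metallated aldimine 7, which hydrolytic work-up converts into the neopentyl aldehyde; the three stereocentres are untouched and the exocyclic alkene cannot move into conjugation under these non-basic conditions.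

Step 5
Reactants: 8 2-[(1S,4R,5R)-4-(TBS-oxy)-5-(hydroxymethyl)-6-methylidenecyclohex-2-en-1-yl]-2-methylpropanal
Product: 9 2-[(1S,4R,5R)-4-(TBS-oxy)-5-(TBDPS-oxymethyl)-6-methylidenecyclohex-2-en-1-yl]-2-methylpropanal
Conditions: TBDPSCl, imidazole, CH2Cl2, 0 °C to rt
Reagents that add atoms: tert-butyl(chloro)diphenylsilane, CC(C)(C)[Si](Cl)(c1ccccc1)c1ccccc1
Why: Imidazole-promoted silylation of the primary alcohol leaves the aldehyde alone, and the robust TBDPS group is chosen so that the allylic TBS ether can later be removed in its presence.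

Step 6
Reactants: 9 2-[(1S,4R,5R)-4-(TBS-oxy)-5-(TBDPS-oxymethyl)-6-methylidenecyclohex-2-en-1-yl]-2-methylpropanal; 10 prop-2-enal (acrolein)
Product: 13 (4aS,7R,8R,8aR)-7-(TBS-oxy)-8-(TBDPS-oxymethyl)-3-hydroxy-4,4,8a-trimethyl-1,2,3,4,4a,7,8,8a-octahydronaphthalene-2-carbaldehyde (C2/C3 epimer mixture), via tertiary radical 11 (not isolated), via iron enolate 12 (not isolated)
Conditions: Fe(acac)3 (0.3 equiv), PhSiH3 (2.5 equiv), 10 (3 equiv, added slowly), EtOH/ethylene glycol (5:1), degassed, 0 °C to rt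
Reagents that add atoms: none
Why: An iron hydride formed from Fe(acac)3 and PhSiH3 transfers a hydrogen atom to the exocyclic CH2 of the 1,1-disubstituted alkene (this CH2 becomes the angular methyl), the tertiary C10 radical 11 adds to acrolein (Giese addition, C1–C10), and reduction of the adduct radical by divalent iron gives enolate 12, which closes onto the non-enolisable neopentyl aldehyde C3 (C2–C3). The closest known reaction type is the iron-catalysed HAT-initiated radical–polar crossover annulation of γ,δ-unsaturated aldehydes with enals and enones. Ring A is closed by an intermolecular radical conjugate addition followed by a 6-(enolexo)-exo-trig aldol addition through a chair transition state that should give only the trans-fused decalin, because C1 and C4 are then both equatorial on ring B. The new quaternary stereocentre C10 is set by attack of acrolein on the face of the planar radical opposite to the three cis substituents of ring B (C5 side chain, C9 CH2OTBDPS, pseudoaxial C8 OTBS), which places the methyl cis to C11 and trans to H5; C2 and C3 need no control because both are erased in steps 7 and 8. The step needs hydrogen-atom transfer to the exocyclic methylene in preference to the ring C6=C7 bond, secured by the much faster formation of a tertiary radical from a 1,1-disubstituted alkene than of a secondary radical from a 1,2-disubstituted one, and it needs trapping by acrolein to outrun reduction of the radical, secured by excess acrolein and its high reactivity towards nucleophilic tertiary radicals.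

Step 7
Reactants: 13 (4aS,7R,8R,8aR)-7-(TBS-oxy)-8-(TBDPS-oxymethyl)-3-hydroxy-4,4,8a-trimethyl-1,2,3,4,4a,7,8,8a-octahydronaphthalene-2-carbaldehyde
Product: 14 (4aS,7R,8R,8aR)-7-(TBS-oxy)-8-(TBDPS-oxymethyl)-3-hydroxy-4,4,8a-trimethyl-1,2,3,4,4a,7,8,8a-octahydronaphthalene-2-carboxylic acid
Conditions: NaClO2, NaH2PO4, 2-methylbut-2-ene, t-BuOH/THF/H2O, 0 °C to rt
Reagents that add atoms: sodium chlorite, [Na+].[O-]Cl=O
Why: Pinnick oxidation of an aldehyde to the acid is mild enough for the silyl ethers and the β-hydroxy group, and 2-methylbut-2-ene scavenges the hypochlorous acid that would otherwise attack the ring alkene.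

Step 8
Reactants: 14 (4aS,7R,8R,8aR)-7-(TBS-oxy)-8-(TBDPS-oxymethyl)-3-hydroxy-4,4,8a-trimethyl-1,2,3,4,4a,7,8,8a-octahydronaphthalene-2-carboxylic acid
Product: 16 (4aR,5R,6R,8aS)-6-(TBS-oxy)-5-(TBDPS-oxymethyl)-1,1,4a-trimethyl-3,4,4a,5,6,8a-hexahydronaphthalen-2(1H)-one, via keto acid 15 (not isolated)
Conditions: Dess–Martin periodinane, CH2Cl2, 0 °C to rt; then toluene, 60 °C
Reagents that add atoms: none
Why: Dess–Martin oxidation of the secondary alcohol gives β-keto acid 15, which should lose CO2 through the usual six-membered transition state on gentle warming, so that the activating carbon is removed and C2 returns to CH2.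

Step 9
Reactants: 16 (4aR,5R,6R,8aS)-6-(TBS-oxy)-5-(TBDPS-oxymethyl)-1,1,4a-trimethyl-3,4,4a,5,6,8a-hexahydronaphthalen-2(1H)-one
Product: 17 (2S,4aR,5R,6R,8aS)-6-(TBS-oxy)-5-(TBDPS-oxymethyl)-1,1,4a-trimethyl-1,2,3,4,4a,5,6,8a-octahydronaphthalen-2-ol
Conditions: LiBH(s-Bu)3, THF, −78 °C; H2O quench
Reagents that add atoms: none
Why: The bulky tri-sec-butylborohydride should attack the 4,4-dimethyl-3-ketone along the equatorial trajectory, because axial approach past the axial hydrogens at C1 and C5 is blocked for so large a reagent, and so give the axial (3S) alcohol, as is usual for Selectride reductions of 4,4-dimethyl-3-keto decalins.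

Step 10
Reactants: 17 (2S,4aR,5R,6R,8aS)-6-(TBS-oxy)-5-(TBDPS-oxymethyl)-1,1,4a-trimethyl-1,2,3,4,4a,5,6,8a-octahydronaphthalen-2-ol
Product: 18 (1R,2R,4aS,6S,8aR)-1-(TBDPS-oxymethyl)-5,5,8a-trimethyl-1,2,4a,5,6,7,8,8a-octahydronaphthalene-2,6-diol
Conditions: HF·pyridine, pyridine, THF, 0 °C to rt
Reagents that add atoms: none
Why: Buffered HF·pyridine cleaves the secondary TBS ether much faster than the primary TBDPS ether, the standard basis for telling these two silyl groups apart.

Step 11
Reactants: 18 (1R,2R,4aS,6S,8aR)-1-(TBDPS-oxymethyl)-5,5,8a-trimethyl-1,2,4a,5,6,7,8,8a-octahydronaphthalene-2,6-diol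
Product: 19 (1R,4aS,6S,8aR)-1-(TBDPS-oxymethyl)-6-hydroxy-5,5,8a-trimethyl-4a,5,6,7,8,8a-hexahydronaphthalen-2(1H)-one
Conditions: MnO2 (excess), CH2Cl2, rt
Reagents that add atoms: none
Why: MnO2 oxidises only the allylic alcohol at C8 and leaves the saturated, hindered C3 alcohol untouched, giving the C6=C7–C8=O enone needed for methylenation.

Step 12
Reactants: 19 (1R,4aS,6S,8aR)-1-(TBDPS-oxymethyl)-6-hydroxy-5,5,8a-trimethyl-4a,5,6,7,8,8a-hexahydronaphthalen-2(1H)-one
Product: 20 (2S,4aR,5R,8aS)-5-(TBDPS-oxymethyl)-1,1,4a-trimethyl-6-methylidene-1,2,3,4,4a,5,6,8a-octahydronaphthalen-2-ol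
Conditions: Ph3PCH3Br, KOtBu (excess), THF, 0 °C to rt
Reagents that add atoms: methyltriphenylphosphonium bromide, C[P+](c1ccccc1)(c1ccccc1)c1ccccc1.[Br-]
Why: Wittig methylenation of the enone carbonyl (1,2-addition of the non-stabilised ylide) should install the exocyclic C8=C12 bond and with it the conjugated diene; the C3 alkoxide formed with excess ylide is inert and C9 already has its more stable equatorial configuration.

Step 13
Reactants: 20 (2S,4aR,5R,8aS)-5-(TBDPS-oxymethyl)-1,1,4a-trimethyl-6-methylidene-1,2,3,4,4a,5,6,8a-octahydronaphthalen-2-ol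
Product: 21 (2S,4aR,5R,8aS)-5-(hydroxymethyl)-1,1,4a-trimethyl-6-methylidene-1,2,3,4,4a,5,6,8a-octahydronaphthalen-2-ol
Conditions: Bu4NF, THF, rt
Reagents that add atoms: none
Why: Fluoride cleaves the remaining silyl ether under near-neutral conditions that should not disturb the diene or the allylic C9 centre.

Step 14
Reactants: 21 (2S,4aR,5R,8aS)-5-(hydroxymethyl)-1,1,4a-trimethyl-6-methylidene-1,2,3,4,4a,5,6,8a-octahydronaphthalen-2-ol; 22 7-hydroxy-2H-chromen-2-one (umbelliferone)
Product: 23 7-{[(1R,4aS,6S,8aR)-6-hydroxy-5,5,8a-trimethyl-2-methylidene-1,2,4a,5,6,7,8,8a-octahydronaphthalen-1-yl]methoxy}-2H-chromen-2-one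
Conditions: PPh3, DIAD, THF, 0 °C to rt
Reagents that add atoms: none
Why: Mitsunobu etherification with the acidic phenol should take place only at the primary C11 alcohol, the axial neopentyl C3 alcohol being too hindered to be activated or displaced; no stereocentre is involved.

## Compound list

1 | 2,2-dimethylpent-4-enenitrile | C=CCC(C)(C)C#N | starting material
2 | (E)-but-2-enal (crotonaldehyde) | C/C=C/C=O | starting material
3 | (4E)-2,2-dimethyl-6-oxohex-4-enenitrile | N#CC(C)(C)C/C=C/C=O | intermediate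
4 | (3E,5E)-6-(TBS-oxy)-2,2-dimethylhexa-3,5-dienenitrile | N#CC(C)(C)/C=C/C=C/O[Si](C)(C)C(C)(C)C | intermediate
5 | ethyl buta-2,3-dienoate | C=C=CC(=O)OCC | starting material
6 | ethyl (1S,2R,5S)-2-(TBS-oxy)-5-(2-cyanopropan-2-yl)-6-methylidenecyclohex-3-ene-1-carboxylate (all-cis) | [C@@H]1(O[Si](C)(C)C(C)(C)C)C=C[C@H](C(C)(C)C#N)C(=C)[C@@H]1C(=O)OCC | intermediate
7 | 2-[(1S,4R,5R)-4-(TBS-oxy)-5-(hydroxymethyl)-6-methylidenecyclohex-2-en-1-yl]-2-methylpropan-1-imine (formed as its aluminium derivative, not isolated) | [C@@H]1(O[Si](C)(C)C(C)(C)C)C=C[C@H](C(C)(C)C=N)C(=C)[C@@H]1CO | intermediate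
8 | 2-[(1S,4R,5R)-4-(TBS-oxy)-5-(hydroxymethyl)-6-methylidenecyclohex-2-en-1-yl]-2-methylpropanal | [C@@H]1(O[Si](C)(C)C(C)(C)C)C=C[C@H](C(C)(C)C=O)C(=C)[C@@H]1CO | intermediate
9 | 2-[(1S,4R,5R)-4-(TBS-oxy)-5-(TBDPS-oxymethyl)-6-methylidenecyclohex-2-en-1-yl]-2-methylpropanal | [C@@H]1(O[Si](C)(C)C(C)(C)C)C=C[C@H](C(C)(C)C=O)C(=C)[C@@H]1CO[Si](c2ccccc2)(c2ccccc2)C(C)(C)C | intermediate
10 | prop-2-enal (acrolein) | C=CC=O | starting material
11 | tertiary radical from 9 after hydrogen-atom addition to the exocyclic CH2 (radical centre at C10, which now bears CH3; not isolated) | [C@@H]1(O[Si](C)(C)C(C)(C)C)C=C[C@H](C(C)(C)C=O)[C](C)[C@@H]1CO[Si](c2ccccc2)(c2ccccc2)C(C)(C)C | intermediate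
12 | enolate of the conjugate adduct of 11 with acrolein (3-oxidoprop-2-enyl chain on quaternary C10; trivalent-iron enolate drawn as the free anion; not isolated) | [C@@H]1(O[Si](C)(C)C(C)(C)C)C=C[C@H](C(C)(C)C=O)[C@@](C)(CC=C[O-])[C@@H]1CO[Si](c2ccccc2)(c2ccccc2)C(C)(C)C | intermediate
13 | (4aS,7R,8R,8aR)-7-(TBS-oxy)-8-(TBDPS-oxymethyl)-3-hydroxy-4,4,8a-trimethyl-1,2,3,4,4a,7,8,8a-octahydronaphthalene-2-carbaldehyde (C2/C3 open) | [C@@H]1(O[Si](C)(C)C(C)(C)C)C=C[C@@H]2C(C)(C)C(O)C(C=O)C[C@@]2(C)[C@@H]1CO[Si](c3ccccc3)(c3ccccc3)C(C)(C)C | intermediate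
14 | (4aS,7R,8R,8aR)-7-(TBS-oxy)-8-(TBDPS-oxymethyl)-3-hydroxy-4,4,8a-trimethyl-1,2,3,4,4a,7,8,8a-octahydronaphthalene-2-carboxylic acid (C2/C3 open) | [C@@H]1(O[Si](C)(C)C(C)(C)C)C=C[C@@H]2C(C)(C)C(O)C(C(=O)O)C[C@@]2(C)[C@@H]1CO[Si](c3ccccc3)(c3ccccc3)C(C)(C)C | intermediate
15 | (4aS,7R,8R,8aR)-7-(TBS-oxy)-8-(TBDPS-oxymethyl)-4,4,8a-trimethyl-3-oxo-1,2,3,4,4a,7,8,8a-octahydronaphthalene-2-carboxylic acid (C2 open; not isolated) | [C@@H]1(O[Si](C)(C)C(C)(C)C)C=C[C@@H]2C(C)(C)C(=O)C(C(=O)O)C[C@@]2(C)[C@@H]1CO[Si](c3ccccc3)(c3ccccc3)C(C)(C)C | intermediate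
16 | (4aR,5R,6R,8aS)-6-(TBS-oxy)-5-(TBDPS-oxymethyl)-1,1,4a-trimethyl-3,4,4a,5,6,8a-hexahydronaphthalen-2(1H)-one | [C@@H]1(O[Si](C)(C)C(C)(C)C)C=C[C@@H]2C(C)(C)C(=O)CC[C@@]2(C)[C@@H]1CO[Si](c3ccccc3)(c3ccccc3)C(C)(C)C | intermediate
17 | (2S,4aR,5R,6R,8aS)-6-(TBS-oxy)-5-(TBDPS-oxymethyl)-1,1,4a-trimethyl-1,2,3,4,4a,5,6,8a-octahydronaphthalen-2-ol (axial OH) | [C@@H]1(O[Si](C)(C)C(C)(C)C)C=C[C@@H]2C(C)(C)[C@@H](O)CC[C@@]2(C)[C@@H]1CO[Si](c3ccccc3)(c3ccccc3)C(C)(C)C | intermediate
18 | (1R,2R,4aS,6S,8aR)-1-(TBDPS-oxymethyl)-5,5,8a-trimethyl-1,2,4a,5,6,7,8,8a-octahydronaphthalene-2,6-diol | [C@@H]1(O)C=C[C@@H]2C(C)(C)[C@@H](O)CC[C@@]2(C)[C@@H]1CO[Si](c3ccccc3)(c3ccccc3)C(C)(C)C | intermediate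
19 | (1R,4aS,6S,8aR)-1-(TBDPS-oxymethyl)-6-hydroxy-5,5,8a-trimethyl-4a,5,6,7,8,8a-hexahydronaphthalen-2(1H)-one | O=C1C=C[C@@H]2C(C)(C)[C@@H](O)CC[C@@]2(C)[C@@H]1CO[Si](c3ccccc3)(c3ccccc3)C(C)(C)C | intermediate
20 | (2S,4aR,5R,8aS)-5-(TBDPS-oxymethyl)-1,1,4a-trimethyl-6-methylidene-1,2,3,4,4a,5,6,8a-octahydronaphthalen-2-ol | C=C1C=C[C@@H]2C(C)(C)[C@@H](O)CC[C@@]2(C)[C@@H]1CO[Si](c3ccccc3)(c3ccccc3)C(C)(C)C | intermediate
21 | (2S,4aR,5R,8aS)-5-(hydroxymethyl)-1,1,4a-trimethyl-6-methylidene-1,2,3,4,4a,5,6,8a-octahydronaphthalen-2-ol | C=C1C=C[C@@H]2C(C)(C)[C@@H](O)CC[C@@]2(C)[C@@H]1CO | intermediate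
22 | 7-hydroxy-2H-chromen-2-one (umbelliferone) | Oc1ccc2ccc(=O)oc2c1 | starting material
23 | 7-{[(1R,4aS,6S,8aR)-6-hydroxy-5,5,8a-trimethyl-2-methylidene-1,2,4a,5,6,7,8,8a-octahydronaphthalen-1-yl]methoxy}-2H-chromen-2-one | C=C1C=C[C@@H]2C(C)(C)[C@@H](O)CC[C@@]2(C)[C@@H]1COc1ccc2ccc(=O)oc2c1 | target

## Step count and risks

Total step count: 14. Longest linear sequence: 14 steps (1 to 23).

Steps most likely to fail:

1. Step 3 (bears the label). What may go wrong: insufficient enantiofacial or endo control, inhibition of the boron Lewis acid by the nitrile, or silyl transfer from the dienol ether that turns the cycloaddition into a stepwise Mukaiyama–Michael addition. Fallback (auxiliary control in place of catalyst control, known chemistry): setting out from 4, the cycloaddition is run under EtAlCl2 (CH2Cl2, −78 °C) with the chiral allenic ester (1S,2R,5S)-5-methyl-2-(2-phenylpropan-2-yl)cyclohexyl buta-2,3-dienoate F1, which is made from (+)-8-phenylmenthol and but-3-ynoic acid by carbodiimide/DMAP esterification, the amine isomerising the alkynoate to the allenoate. The aryl group shields one face of the dienophile, and the all-cis adduct (1S,2R,5S)-5-methyl-2-(2-phenylpropan-2-yl)cyclohexyl (1S,2R,5S)-2-(TBS-oxy)-5-(2-cyanopropan-2-yl)-6-methylidenecyclohex-3-ene-1-carboxylate F2 is separated from its diastereomer by chromatography (the antipodal auxiliary is used if the facial sense proves opposite). Treatment of F2 with i-Bu2AlH as in step 4 cleaves the auxiliary ester and reduces the nitrile, so the route is rejoined at 8.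

2. Step 6 (key step). What may go wrong: reduction of the tertiary radical before it meets acrolein, conjugate addition without ring closure, or oligomerisation of acrolein under the iron hydride conditions. Fallback (the two bonds made in separate operations, known chemistry): setting out from 9, iron-hydride reductive olefin coupling with allyl acrylate (Fe(acac)3, PhSiH3, EtOH/ethylene glycol) forms only the C1–C10 bond and should give prop-2-en-1-yl 3-[(1R,2S,5R,6R)-5-(TBS-oxy)-6-(TBDPS-oxymethyl)-1-methyl-2-(2-methyl-1-oxopropan-2-yl)cyclohex-3-en-1-yl]propanoate F3. LiN(SiMe3)2 (THF, −78 °C) then closes ring A by intramolecular ester-enolate aldol addition onto the non-enolisable aldehyde to give prop-2-en-1-yl (4aS,7R,8R,8aR)-7-(TBS-oxy)-8-(TBDPS-oxymethyl)-3-hydroxy-4,4,8a-trimethyl-1,2,3,4,4a,7,8,8a-octahydronaphthalene-2-carboxylate F4. Dess–Martin oxidation gives the β-keto ester prop-2-en-1-yl (4aS,7R,8R,8aR)-7-(TBS-oxy)-8-(TBDPS-oxymethyl)-4,4,8a-trimethyl-3-oxo-1,2,3,4,4a,7,8,8a-octahydronaphthalene-2-carboxylate F5, and Pd(PPh3)4 with morpholine removes the allyl group with loss of CO2, so the route is rejoined at 16.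

3. Step 12. What may go wrong: the basic ylide deprotonates the enone at C9 (or at C5 through the dienolate) instead of adding to the hindered carbonyl, which would lead to β-elimination of the silyloxy group or loss of the ring-fusion configuration. Fallback (two-step Peterson olefination with a non-basic nucleophile): setting out from 19, Me3SiCH2MgCl pre-mixed with anhydrous CeCl3 (THF, −78 °C) adds 1,2 to the enone to give (1R,4aS,6S,8aR)-1-(TBDPS-oxymethyl)-5,5,8a-trimethyl-2-[(trimethylsilyl)methyl]-1,2,4a,5,6,7,8,8a-octahydronaphthalene-2,6-diol F6, and KH (THF, 0 °C to rt) then eliminates the silanolate, so the route is rejoined at 20.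

Further compounds
F1 | step 3 | (1S,2R,5S)-5-methyl-2-(2-phenylpropan-2-yl)cyclohexyl buta-2,3-dienoate | C=C=CC(=O)O[C@H]1C[C@@H](C)CC[C@@H]1C(C)(C)c2ccccc2
F2 | step 3 | (1S,2R,5S)-5-methyl-2-(2-phenylpropan-2-yl)cyclohexyl (1S,2R,5S)-2-(TBS-oxy)-5-(2-cyanopropan-2-yl)-6-methylidenecyclohex-3-ene-1-carboxylate | [C@@H]1(O[Si](C)(C)C(C)(C)C)C=C[C@H](C(C)(C)C#N)C(=C)[C@@H]1C(=O)O[C@H]2C[C@@H](C)CC[C@@H]2C(C)(C)c3ccccc3
F3 | step 6 | prop-2-en-1-yl 3-[(1R,2S,5R,6R)-5-(TBS-oxy)-6-(TBDPS-oxymethyl)-1-methyl-2-(2-methyl-1-oxopropan-2-yl)cyclohex-3-en-1-yl]propanoate | [C@@H]1(O[Si](C)(C)C(C)(C)C)C=C[C@H](C(C)(C)C=O)[C@@](C)(CCC(=O)OCC=C)[C@@H]1CO[Si](c2ccccc2)(c2ccccc2)C(C)(C)C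
F4 | step 6 | prop-2-en-1-yl (4aS,7R,8R,8aR)-7-(TBS-oxy)-8-(TBDPS-oxymethyl)-3-hydroxy-4,4,8a-trimethyl-1,2,3,4,4a,7,8,8a-octahydronaphthalene-2-carboxylate (C2/C3 open) | [C@@H]1(O[Si](C)(C)C(C)(C)C)C=C[C@@H]2C(C)(C)C(O)C(C(=O)OCC=C)C[C@@]2(C)[C@@H]1CO[Si](c3ccccc3)(c3ccccc3)C(C)(C)C
F5 | step 6 | prop-2-en-1-yl (4aS,7R,8R,8aR)-7-(TBS-oxy)-8-(TBDPS-oxymethyl)-4,4,8a-trimethyl-3-oxo-1,2,3,4,4a,7,8,8a-octahydronaphthalene-2-carboxylate (C2 open) | [C@@H]1(O[Si](C)(C)C(C)(C)C)C=C[C@@H]2C(C)(C)C(=O)C(C(=O)OCC=C)C[C@@]2(C)[C@@H]1CO[Si](c3ccccc3)(c3ccccc3)C(C)(C)C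
F6 | step 12 | (1R,4aS,6S,8aR)-1-(TBDPS-oxymethyl)-5,5,8a-trimethyl-2-[(trimethylsilyl)methyl]-1,2,4a,5,6,7,8,8a-octahydronaphthalene-2,6-diol (C2 open) | OC1(C[Si](C)(C)C)C=C[C@@H]2C(C)(C)[C@@H](O)CC[C@@]2(C)[C@@H]1CO[Si](c3ccccc3)(c3ccccc3)C(C)(C)C
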